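**Retrosynthetic overview**

1. The target loses two MOM groups and is then cut at both enone Cα=Cβ bonds (two Claisen–Schmidt condensations). This gives a ring B aldehyde, a ring D methyl ketone, and a ring A/ring C diaryl ether core with an acetyl group on ring A and a formyl group on ring C.
2. The core comes from methyl 4-(2,4-dimethoxyphenoxy)benzoate by Friedel–Crafts acetylation with ortho-demethylation on ring A, then redox adjustment of the ester and masking of the aldehyde as its dimethyl acetal.
3. That benzoate comes from methyl coumalate and an aryl ethynyl ether by (4+2) cycloaddition and loss of CO2. The feature used is ring C, a 1,4-disubstituted benzene with the diaryl ether oxygen on C4 and the future enone β-carbon on C1. This para O/C pattern is what C3/C6 of a 5-carboxy-2-pyrone and an oxygen-substituted alkyne deliver.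
4. The aryl ethynyl ether comes from 2,4-dimethoxyphenol and trichloroethylene, so the O–C bond to ring C is made before that ring exists.
5. Ring order: rings A, B and D are bought as benzenes; ring C is the only ring formed.

Key step: step 3

Remark on the chemistry: ring A is the 2-hydroxy-4-methoxy-5-aryloxyphenyl ketone ring, ring B the 4-hydroxyphenyl ring, ring C the para-phenylene and ring D the 2,4-dihydroxyphenyl ring. The target has no stereocentre, only two E-alkenes.

**Route**

Step 1
Reactants: 1 2,4-dimethoxyphenol; 2 trichloroethylene
Product: 4 (E)-1-[(1,2-dichloroethenyl)oxy]-2,4-dimethoxybenzene, via dichloroacetylene 3 (not isolated)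
Conditions: K2CO3, DMF, 70 °C
Reagents that add atoms: none
Why: Base-mediated dehydrochlorination of trichloroethylene gives dichloroacetylene, to which the phenoxide adds in anti fashion (elimination–addition vinylic substitution), the established way to aryl (E)-1,2-dichlorovinyl ethers.

Step 2
Reactants: 4 (E)-1-[(1,2-dichloroethenyl)oxy]-2,4-dimethoxybenzene
Product: 7 1-(ethynyloxy)-2,4-dimethoxybenzene, via chloroalkynyl ether 5 (not isolated), via lithium aryloxyacetylide 6 (not isolated)
Conditions: n-BuLi (2.5 equiv), Et2O, −78 → −40 °C; then H2O, −78 °C; used at once as a toluene solution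
Reagents that add atoms: none
Why: n-BuLi removes the vinylic proton and chloride is lost (β-elimination) to the chloroalkynyl ether, a second equivalent performs chlorine–lithium exchange to the acetylide, and cold protonation should give the terminal ynol ether (Greene-type conversion of a dichlorovinyl ether into an alkynyl ether).

Step 3
Reactants: 7 1-(ethynyloxy)-2,4-dimethoxybenzene; 8 methyl coumalate
Product: 10 methyl 4-(2,4-dimethoxyphenoxy)benzoate, via bicyclic lactone 9 (not isolated)
Conditions: 8 (2 equiv), BHT (cat.), PhMe, 90 °C, sealed tube
Reagents that add atoms: none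
Why: The 2-pyrone is an electron-poor diene (C3=C4–C5=C6, lowered in energy by the lactone carbonyl and the C5 ester) and the ynol ether an electron-rich 2π partner, so an inverse-electron-demand (4+2) cycloaddition, probably asynchronous with the bond from the terminal alkyne carbon to C6 running ahead, should give the 2-oxabicyclo[2.2.2]octadienone 9, which loses CO2 by retro-(4+2) at the reaction temperature. The closest known reaction type is the cycloaddition–decarboxylation of methyl coumalate with enol ethers, ketene acetals and heteroatom-substituted alkynes to para-substituted benzoates; the aryl ethynyl ether is a new member of that dienophile class, not a new reaction. Ring C is closed intermolecularly in the cycloaddition itself (two C–C bonds, C6–CH and C3–C(OAr), a six-membered ring from four pyrone carbons and the two alkyne carbons) and becomes aromatic directly on CO2 loss because the dienophile is an alkyne, so no oxidation or elimination is needed. The two bridgehead centres of 9 form as a racemate and vanish on aromatisation, so no stereocontrol is required. The selectivity needed is para over meta: the largest HOMO coefficient of the ynol ether lies on the terminal carbon (β to oxygen) and the most electrophilic diene terminus of the coumalate is C6 (β to the ester and the vinylogous end of the lactone), so these two join and the oxygen-bearing carbon ends 1,4 to the ester carbon. The aryl ether has no sp3 C–H β to oxygen, so the retro-ene loss of ketene that limits alkyl ynol ethers on heating is closed, and the excess of pyrone keeps capture faster than self-condensation of 7.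

Step 4
Reactants: 10 methyl 4-(2,4-dimethoxyphenoxy)benzoate
Product: 12 methyl 4-(5-acetyl-4-hydroxy-2-methoxyphenoxy)benzoate, via dimethoxy ketone 11 (not isolated)
Conditions: AcCl, AlCl3 (3.5 equiv), CH2Cl2, 0 → 40 °C; then ice-water
Reagents that add atoms: acetyl chloride, CC(=O)Cl
Why: Friedel–Crafts acylation should occur only on ring A (ring C is deactivated by the ester) at C5 (aryloxy carbon = C1), the position para to the C2 methoxy and ortho to the C4 methoxy, and excess AlCl3 then cleaves the methyl ether next to the new carbonyl through a six-membered aluminium chelate, as in the known conversion of 1,2,4-trimethoxybenzene into 2-hydroxy-4,5-dimethoxyacetophenone.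

Step 5
Reactants: 12 methyl 4-(5-acetyl-4-hydroxy-2-methoxyphenoxy)benzoate
Product: 13 2-(1-hydroxyethyl)-4-[4-(hydroxymethyl)phenoxy]-5-methoxyphenol (racemic)
Conditions: LiAlH4 (2.5 equiv), THF, 0 °C; then Na2SO4·10H2O; crude product used directly
Reagents that add atoms: none
Why: Hydride reduction with LiAlH4 takes the ester to the primary benzylic alcohol and, since no hydride separates an ester from an aryl ketone, also the ketone to a secondary alcohol whose racemic centre is erased in step 6; the neutral work-up avoids ionisation of the electron-rich benzylic alcohol.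

Step 6
Reactants: 13 2-(1-hydroxyethyl)-4-[4-(hydroxymethyl)phenoxy]-5-methoxyphenol
Product: 14 4-(5-acetyl-4-hydroxy-2-methoxyphenoxy)benzaldehyde
Conditions: MnO2 (activated, 20 equiv), CH2Cl2, rt
Reagents that add atoms: none
Why: MnO2 oxidises benzylic alcohols selectively and stops at the aldehyde, so both carbinols should return to carbonyl groups under neutral conditions that leave the phenol alone (heterogeneous benzylic oxidation).

Step 7
Reactants: 14 4-(5-acetyl-4-hydroxy-2-methoxyphenoxy)benzaldehyde
Product: 15 1-{5-[4-(dimethoxymethyl)phenoxy]-2-hydroxy-4-methoxyphenyl}ethan-1-one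
Conditions: HC(OMe)3, MeOH, TsOH·H2O (cat.), rt; then Et3N
Reagents that add atoms: trimethyl orthoformate, COC(OC)OC; methanol, CO
Why: Acid-catalysed acetalisation is much faster and more favourable for the aryl aldehyde than for the ortho-hydroxyaryl ketone, whose carbonyl is deactivated by the para-methoxy group and the internal hydrogen bond, so only the aldehyde should be masked and the later aldol partner roles are fixed.

Step 8
Reactants: 16 4-hydroxybenzaldehyde
Product: 17 4-(methoxymethoxy)benzaldehyde
Conditions: MOMCl, K2CO3, acetone, 0 °C → rt
Reagents that add atoms: chloromethyl methyl ether, COCCl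
Why: O-alkylation of the phenoxide with chloromethyl methyl ether (MOM protection, Williamson type) removes the acidic phenol that would deactivate the aldehyde as its phenoxide in the condensation.

Step 9
Reactants: 15 1-{5-[4-(dimethoxymethyl)phenoxy]-2-hydroxy-4-methoxyphenyl}ethan-1-one; 17 4-(methoxymethoxy)benzaldehyde
Product: 19 4-{4-hydroxy-2-methoxy-5-[(E)-3-[4-(methoxymethoxy)phenyl]prop-2-enoyl]phenoxy}benzaldehyde, via acetal chalcone 18 (not isolated)
Conditions: KOH (aq. 50%), EtOH, rt; then 1 M HCl to pH 2, THF, rt, 30 min
Reagents that add atoms: water, O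
Why: Claisen–Schmidt condensation (aldol addition, then E1cB dehydration) of the ring A methyl ketone with the non-enolisable aldehyde should give the thermodynamically favoured E-enone while the acetal is inert to base, and the brief aqueous acid of the work-up hydrolyses the dimethyl acetal much faster than the aryl MOM ether.

Step 10
Reactants: 20 1-(2,4-dihydroxyphenyl)ethan-1-one
Product: 21 1-[2-hydroxy-4-(methoxymethoxy)phenyl]ethan-1-one
Conditions: MOMCl (1.1 equiv), K2CO3, acetone, rt
Reagents that add atoms: chloromethyl methyl ether, COCCl
Why: Under K2CO3 only the 4-hydroxyl should be alkylated, because the 2-hydroxyl is held in a hydrogen bond to the ketone (selective MOM protection).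

Step 11
Reactants: 19 4-{4-hydroxy-2-methoxy-5-[(E)-3-[4-(methoxymethoxy)phenyl]prop-2-enoyl]phenoxy}benzaldehyde; 21 1-[2-hydroxy-4-(methoxymethoxy)phenyl]ethan-1-one
Product: 22 (E)-1-[2-hydroxy-5-(4-{(E)-3-[2-hydroxy-4-(methoxymethoxy)phenyl]-3-oxoprop-1-en-1-yl}phenoxy)-4-methoxyphenyl]-3-[4-(methoxymethoxy)phenyl]prop-2-en-1-one
Conditions: KOH (aq. 50%), EtOH, rt, argon; then dilute HCl to pH 5, 0 °C
Reagents that add atoms: none
Why: Claisen–Schmidt condensation in which aldehyde 19 has no enolisable carbonyl left (its ketone is already an enone), so the only enolate is that of 21, and aldol addition followed by E1cB dehydration should give the second E-enone.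

Step 12
Reactants: 22 bis-MOM bichalcone from step 11
Product: 23 rhuschalcone III
Conditions: 3 M HCl, MeOH, 60 °C, short reaction time
Reagents that add atoms: none
Why: Acid-catalysed acetal cleavage (MOM removal) in methanol should free the two phenols as in standard hydroxychalcone syntheses, with the E-enones untouched and the short heating limiting oxa-Michael closure to flavanones.

**Compound list**

1 | 2,4-dimethoxyphenol | COc1ccc(O)c(OC)c1 | starting material
2 | trichloroethylene | ClC=C(Cl)Cl | starting material
3 | dichloroacetylene (formed in the flask) | ClC#CCl | intermediate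
4 | (E)-1-[(1,2-dichloroethenyl)oxy]-2,4-dimethoxybenzene | Cl/C=C(/Cl)Oc1ccc(OC)cc1OC | intermediate
5 | 1-[(chloroethynyl)oxy]-2,4-dimethoxybenzene (formed in the flask) | ClC#COc1ccc(OC)cc1OC | intermediate
6 | lithium 2-(2,4-dimethoxyphenoxy)ethynide (formed in the flask) | [Li]C#COc1ccc(OC)cc1OC | intermediate
7 | 1-(ethynyloxy)-2,4-dimethoxybenzene | C#COc1ccc(OC)cc1OC | intermediate
8 | methyl coumalate (methyl 2-oxo-2H-pyran-5-carboxylate) | COC(=O)C1=COC(=O)C=C1 | starting material
9 | methyl 5-(2,4-dimethoxyphenoxy)-3-oxo-2-oxabicyclo[2.2.2]octa-5,7-diene-7-carboxylate (racemic, formed in the flask) | O=C1OC2C=C(Oc3ccc(OC)cc3OC)C1C=C2C(=O)OC | intermediate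
10 | methyl 4-(2,4-dimethoxyphenoxy)benzoate | COC(=O)c1ccc(Oc2ccc(OC)cc2OC)cc1 | intermediate
11 | methyl 4-(5-acetyl-2,4-dimethoxyphenoxy)benzoate (formed in the flask) | COC(=O)c1ccc(Oc2cc(C(C)=O)c(OC)cc2OC)cc1 | intermediate
12 | methyl 4-(5-acetyl-4-hydroxy-2-methoxyphenoxy)benzoate | COC(=O)c1ccc(Oc2cc(C(C)=O)c(O)cc2OC)cc1 | intermediate
13 | 2-(1-hydroxyethyl)-4-[4-(hydroxymethyl)phenoxy]-5-methoxyphenol (racemic) | CC(O)c1cc(Oc2ccc(CO)cc2)c(OC)cc1O | intermediate
14 | 4-(5-acetyl-4-hydroxy-2-methoxyphenoxy)benzaldehyde | CC(=O)c1cc(Oc2ccc(C=O)cc2)c(OC)cc1O | intermediate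
15 | 1-{5-[4-(dimethoxymethyl)phenoxy]-2-hydroxy-4-methoxyphenyl}ethan-1-one | CC(=O)c1cc(Oc2ccc(C(OC)OC)cc2)c(OC)cc1O | intermediate
16 | 4-hydroxybenzaldehyde | O=Cc1ccc(O)cc1 | starting material
17 | 4-(methoxymethoxy)benzaldehyde | COCOc1ccc(C=O)cc1 | intermediate
18 | (E)-1-{5-[4-(dimethoxymethyl)phenoxy]-2-hydroxy-4-methoxyphenyl}-3-[4-(methoxymethoxy)phenyl]prop-2-en-1-one (formed in the flask) | COCOc1ccc(/C=C/C(=O)c2cc(Oc3ccc(C(OC)OC)cc3)c(OC)cc2O)cc1 | intermediate
19 | 4-{4-hydroxy-2-methoxy-5-[(E)-3-[4-(methoxymethoxy)phenyl]prop-2-enoyl]phenoxy}benzaldehyde | COCOc1ccc(/C=C/C(=O)c2cc(Oc3ccc(C=O)cc3)c(OC)cc2O)cc1 | intermediate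
20 | 1-(2,4-dihydroxyphenyl)ethan-1-one | CC(=O)c1ccc(O)cc1O | starting material
21 | 1-[2-hydroxy-4-(methoxymethoxy)phenyl]ethan-1-one | COCOc1ccc(C(C)=O)c(O)c1 | intermediate
22 | (E)-1-[2-hydroxy-5-(4-{(E)-3-[2-hydroxy-4-(methoxymethoxy)phenyl]-3-oxoprop-1-en-1-yl}phenoxy)-4-methoxyphenyl]-3-[4-(methoxymethoxy)phenyl]prop-2-en-1-one | COCOc1ccc(/C=C/C(=O)c2cc(Oc3ccc(/C=C/C(=O)c4ccc(OCOC)cc4O)cc3)c(OC)cc2O)cc1 | intermediate
23 | rhuschalcone III | COc1cc(O)c(C(=O)/C=C/c2ccc(O)cc2)cc1Oc1ccc(/C=C/C(=O)c2ccc(O)cc2O)cc1 | target

**Step count**

Total: 12 steps. Longest linear sequence: 10 steps (steps 1–7, 9, 11, 12, from 2,4-dimethoxyphenol); steps 8 and 10 prepare the two condensation partners.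

**Steps most likely to fail, with fallbacks**

Step 3. The terminal ynol ether may oligomerise or hydrate on heating faster than it is captured by the pyrone, or bonding may leak to the meta orientation. The fallback sets out from 1 and gives up the pyrone construction of ring C. Nucleophilic aromatic substitution of the phenoxide of 1 on methyl 4-fluorobenzoate (K2CO3, DMSO, 120 °C) forms the diaryl ether bond to a ready-made ring C and should give 10 directly, where the route is rejoined.

Step 2. The terminal aryl ynol ether may be lost to hydration or polymerisation during aqueous work-up and concentration. The fallback sets out from 4. After the n-BuLi stage, acetylide 6 is trapped with Me3SiCl instead of water to give [(2,4-dimethoxyphenoxy)ethynyl]trimethylsilane F1, a capped ynol ether that can be purified and stored. K2CO3 (cat.) in MeOH at 0 °C removes the silyl group just before use, and the toluene extract is taken straight into step 3, so the route is rejoined at 7.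

Step 4. The one-pot acylation/dealkylation may overshoot to loss of the second methyl group (the one flanked by the aryloxy oxygen) or stall before the ortho ether is cleaved. The fallback sets out from 10 and separates the two events. Acetylation with AcOH/(CF3CO)2O and H3PO4 (cat.) (mixed-anhydride Friedel–Crafts acylation, which leaves aryl methyl ethers intact) should give 11 as an isolated compound. BCl3 in CH2Cl2 at −78 → 0 °C then cleaves only the methoxy group ortho to the ketone through the boron chelate, and the route is rejoined at 12.

**Further compounds**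

F0 | step 3 | none | none
F1 | step 2 | [(2,4-dimethoxyphenoxy)ethynyl]trimethylsilane | COc1ccc(OC#C[Si](C)(C)C)c(OC)c1
F0 | step 4 | none | none
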